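**Retrosynthetic overview**
- The target comes from MOM removal and C2 protodesilylation of a 2-trimethylsilyl tris-MOM isoflavone.
- The γ-pyranone ring is formed last, at the convergence: Rh(III) aldehyde C–H activation and oxidative [4+2] annulation of a phloroglucinol-type salicylaldehyde with a chromenyl(trimethylsilyl)acetylene (forms C4–C3 and O1–C2).
- A-ring fragment: resorcinol → bis-MOM ether → Ir C–H borylation/oxidation (third oxygen) → Mg-mediated ortho-formylation.
- B-ring fragment: catechol → mono-MOM → para-iodination → 1,1-dimethylpropargyl ether → Claisen/electrocyclisation (chromene ring, formed first) → Sonogashira with TMS-acetylene (forms the C3–C1′ bond).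

Assumption: the target has no stereocentres and no stereogenic double bond (the only non-aromatic C=C is the endocyclic chromene alkene), so "single enantiomer" requires no stereocontrol.

**A-ring branch**

Step 1
Reactants: 1 resorcinol
Product: 2 1,3-bis(methoxymethoxy)benzene
Conditions: MOMCl (2.4 equiv), i-Pr2NEt, CH2Cl2, 0 °C → rt
Reagents that add atoms: chloromethyl methyl ether, COCCl
Why: Standard phenol O-alkylation (Williamson-type acetal protection) giving base- and metal-stable MOM ethers.

Step 2
Reactants: 2 1,3-bis(methoxymethoxy)benzene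
Product: 3 2-[3,5-bis(methoxymethoxy)phenyl]-4,4,5,5-tetramethyl-1,3,2-dioxaborolane
Conditions: [Ir(OMe)(cod)]2 (1 mol%), dtbpy (2 mol%), B2pin2 (0.6 equiv), THF, 60 °C
Reagents that add atoms: bis(pinacolato)diboron, CC1(C)OB(OC1(C)C)B1OC(C)(C)C(C)(C)O1
Why: Sterically controlled Ir-catalysed aromatic C–H borylation functionalises C5, the only C–H with no ortho substituent in a 1,3-disubstituted arene.

Step 3
Reactants: 3 the aryl pinacol boronate
Product: 4 3,5-bis(methoxymethoxy)phenol
Conditions: 30% H2O2, aq NaOH, THF, 0 °C
Reagents that add atoms: hydrogen peroxide, OO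
Why: Oxidation of the arylboronate (boron-to-oxygen 1,2-aryl migration) gives the phenol under basic conditions that leave the MOM ethers intact.

Step 4
Reactants: 4 3,5-bis(methoxymethoxy)phenol
Product: 5 2-hydroxy-4,6-bis(methoxymethoxy)benzaldehyde
Conditions: MgCl2, Et3N, (CH2O)n, MeCN, reflux
Reagents that add atoms: paraformaldehyde (formaldehyde), C=O
Why: Mg-phenoxide-templated ortho-formylation (Casnati–Skattebøl) delivers formaldehyde only ortho to the free OH, and the two ortho sites are equivalent by symmetry.

**B-ring branch**

Step 5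
Reactants: 6 catechol
Product: 7 2-(methoxymethoxy)phenol
Conditions: NaH (1.0 equiv), MOMCl (1.0 equiv), THF/DMF, 0 °C
Reagents that add atoms: chloromethyl methyl ether, COCCl
Why: Statistical mono-O-alkylation of a symmetrical diol; catechol and the bis-ether are separable and recyclable.

Step 6
Reactants: 7 2-(methoxymethoxy)phenol
Product: 8 4-iodo-2-(methoxymethoxy)phenol (iodine para to the free OH)
Conditions: NaI, NaOH, aq NaOCl (slow addition), MeOH, 0 °C; Na2S2O3 quench, neutralise to pH 7
Reagents that add atoms: sodium iodide, [Na+].[I-]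
Why: Electrophilic aromatic iodination of the phenoxide, which is a far stronger para-director than the OMOM group, so iodine enters para to the oxygen that later becomes the pyran oxygen.

Step 7
Reactants: 8 4-iodo-2-(methoxymethoxy)phenol; 9 3-chloro-3-methylbut-1-yne
Product: 10 4-iodo-2-(methoxymethoxy)-1-[(2-methylbut-3-yn-2-yl)oxy]benzene
Conditions: CuCl2·2H2O (0.5 mol%), DBU, MeCN, 0 °C
Reagents that add atoms: none (new atoms come from 9)
Why: Cu-catalysed propargylic etherification of a phenol with a tertiary propargyl chloride (copper acetylide/allenylidene pathway) gives the hindered aryl 1,1-dimethylpropargyl ether.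

Step 8
Reactants: 10 the aryl propargyl ether
Product: 11 6-iodo-8-(methoxymethoxy)-2,2-dimethyl-2H-chromene
Conditions: o-xylene, 140 °C, N2, sealed tube
Reagents that add atoms: none
Why: Aromatic propargyl Claisen rearrangement to the only free ortho carbon, then 1,5-H shift and oxa-6π electrocyclisation, forms the 2,2-dimethylchromene ring.

Step 9
Reactants: 11 6-iodo-8-(methoxymethoxy)-2,2-dimethyl-2H-chromene; 12 ethynyltrimethylsilane
Product: 13 8-(methoxymethoxy)-2,2-dimethyl-6-[(trimethylsilyl)ethynyl]-2H-chromene
Conditions: PdCl2(PPh3)2 (2 mol%), CuI (4 mol%), Et3N, THF, rt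
Reagents that add atoms: none (new atoms come from 12)
Why: Sonogashira coupling of an aryl iodide at room temperature forms the aryl–C bond that becomes C1′–C3 and leaves the chromene alkene and MOM group untouched.

**Convergence and endgame**

Step 10
Reactants: 5 2-hydroxy-4,6-bis(methoxymethoxy)benzaldehyde (1.2 equiv); 13 the chromenyl(trimethylsilyl)acetylene
Product: 14 5,7-bis(methoxymethoxy)-3-[8-(methoxymethoxy)-2,2-dimethyl-2H-chromen-6-yl]-2-(trimethylsilyl)-4H-chromen-4-one
Conditions: [Cp*Rh(MeCN)3](SbF6)2 (5 mol%), Cu(OAc)2 (2.2 equiv, anhydrous), DCE, 80 °C, N2 (silver-free and aprotic to protect the C(sp)–Si bond)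
Reagents that add atoms: none
Why: Proposed new method: a Cp*Rh(III)-catalysed oxidative [4+2] annulation of a salicylaldehyde with an aryl(trimethylsilyl)acetylene used as a regiocontrolled surrogate for a terminal arylacetylene — phenoxide-directed aldehyde C–H rhodation gives a five-membered acyl-rhodacycle, the alkyne inserts into Rh–C(acyl) with Rh on the silyl-bearing carbon (α-silyl stabilisation of C–Rh and the bulky SiMe3 kept away from the forming C–C bond, the same bias that places silicon next to the heteroatom in Larock-type heteroannulations) so the acyl carbon bonds to the aryl-bearing carbon (future C3), and C–O reductive elimination closes the pyranone with TMS at C2 while Cu(II) reoxidises Rh(I); the closest known reaction type is the Rh-catalysed oxidative coupling of salicylaldehydes with internal diaryl/dialkyl alkynes to 2,3-disubstituted chromones.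

Step 11
Reactants: 14 the 2-trimethylsilyl isoflavone
Product: 15 5,7-bis(methoxymethoxy)-3-[8-(methoxymethoxy)-2,2-dimethyl-2H-chromen-6-yl]-4H-chromen-4-one
Conditions: TBAF·3H2O (1.5 equiv), AcOH (1.5 equiv), THF, 0 °C → rt
Reagents that add atoms: none
Why: Fluoride-mediated protodesilylation of a C(sp2)–Si bond whose carbanion character is stabilised by the adjacent ring oxygen, with AcOH buffering to prevent nucleophilic opening of the pyranone.

Step 12
Reactants: 15 the tris-MOM isoflavone
Product: 16 semilicoisoflavone B, 5,7-dihydroxy-3-(8-hydroxy-2,2-dimethyl-2H-chromen-6-yl)-4H-chromen-4-one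
Conditions: 3 M aq HCl/MeOH (1:5), 50 °C
Reagents that add atoms: none
Why: Acid-catalysed acetal (MOM) hydrolysis releases the three phenols under dilute-acid conditions that 2,2-dimethylchromenes tolerate.

**Compound list**
1 | resorcinol | Oc1cccc(O)c1 | starting material
2 | 1,3-bis(methoxymethoxy)benzene | COCOc1cccc(OCOC)c1 | intermediate
3 | 2-[3,5-bis(methoxymethoxy)phenyl]-4,4,5,5-tetramethyl-1,3,2-dioxaborolane | COCOc1cc(OCOC)cc(c1)B1OC(C)(C)C(C)(C)O1 | intermediate
4 | 3,5-bis(methoxymethoxy)phenol | COCOc1cc(O)cc(OCOC)c1 | intermediate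
5 | 2-hydroxy-4,6-bis(methoxymethoxy)benzaldehyde | COCOc1cc(O)c(C=O)c(OCOC)c1 | intermediate
6 | catechol | Oc1ccccc1O | starting material
7 | 2-(methoxymethoxy)phenol | COCOc1ccccc1O | intermediate
8 | 4-iodo-2-(methoxymethoxy)phenol | COCOc1cc(I)ccc1O | intermediate
9 | 3-chloro-3-methylbut-1-yne | CC(C)(Cl)C#C | starting material
10 | 4-iodo-2-(methoxymethoxy)-1-[(2-methylbut-3-yn-2-yl)oxy]benzene | COCOc1cc(I)ccc1OC(C)(C)C#C | intermediate
11 | 6-iodo-8-(methoxymethoxy)-2,2-dimethyl-2H-chromene | CC1(C)C=Cc2cc(I)cc(OCOC)c2O1 | intermediate
12 | ethynyltrimethylsilane | C#C[Si](C)(C)C | starting material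
13 | 8-(methoxymethoxy)-2,2-dimethyl-6-[(trimethylsilyl)ethynyl]-2H-chromene | CC1(C)C=Cc2cc(C#C[Si](C)(C)C)cc(OCOC)c2O1 | intermediate
14 | 5,7-bis(methoxymethoxy)-3-[8-(methoxymethoxy)-2,2-dimethyl-2H-chromen-6-yl]-2-(trimethylsilyl)-4H-chromen-4-one | CC1(C)C=Cc2cc(-c3c([Si](C)(C)C)oc4cc(OCOC)cc(OCOC)c4c3=O)cc(OCOC)c2O1 | intermediate
15 | 5,7-bis(methoxymethoxy)-3-[8-(methoxymethoxy)-2,2-dimethyl-2H-chromen-6-yl]-4H-chromen-4-one | CC1(C)C=Cc2cc(-c3coc4cc(OCOC)cc(OCOC)c4c3=O)cc(OCOC)c2O1 | intermediate
16 | semilicoisoflavone B (achiral) | CC1(C)C=Cc2cc(-c3coc4cc(O)cc(O)c4c3=O)cc(O)c2O1 | target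

**Totals**
Total step count: 12.
Longest linear sequence: 8 (steps 5–12, catechol to target). The A-ring branch (steps 1–4) runs in parallel.

**Steps most likely to fail, with fallbacks**
1. Step 10 (proposed new Rh annulation). Risks are reversed insertion regiochemistry (which would lead to the flavone skeleton), premature alkyne desilylation with Glaser coupling, and decarbonylation. Fallback, all known chemistry: the 3-iodochromone Suzuki route.
   - Convert 5 to 2-hydroxy-4,6-bis(methoxymethoxy)acetophenone (MeMgBr, then MnO2).
   - Form the enaminone with DMF-DMA and cyclise with I2 to 3-iodo-5,7-bis(methoxymethoxy)chromone.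
   - Convert 11 to its pinacol boronate by Miyaura borylation.
   - Join the two by Pd-catalysed Suzuki–Miyaura coupling to give 15 directly.
2. Step 4 (ortho-formylation of a very electron-rich phenol). Risks are diarylmethane formation and MOM scrambling. Fallback: MOM-protect 4 to 1,3,5-tris(methoxymethoxy)benzene, carry out directed ortho-lithiation with a DMF quench to give 2,4,6-tris(methoxymethoxy)benzaldehyde, then remove one carbonyl-flanking MOM by chelation-assisted cleavage (MgBr2·OEt2).
3. Step 6 (para-iodination). Risks are ortho- and di-iodination and oxidation of the electron-rich phenol. Fallback: omit the iodination and carry 7 through steps 7–8 to 8-(methoxymethoxy)-2,2-dimethyl-2H-chromene. Then use sterically controlled Ir-catalysed C–H borylation at C6, the only ring C–H without an ortho substituent, followed by Cu-catalysed iododeboronation to reach 11.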